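**Plan**
- Retrosynthesis: after global debenzylation, ring C of the upper (epiafzelechin) unit is cut at O1–C8a and C4–C4a. This removes its whole ring A as 3,5-bis(benzyloxy)benzyne and leaves a threo, trans-epoxy alcohol attached to C8 of a perbenzylated procyanidin B2.
- The epoxy alcohol is traced back through ketone reduction, enone epoxidation and Claisen–Schmidt condensation to the dimer 8-carbaldehyde. The dimer is cut at its 4β→8 bond into two epicatechin-derived halves.
- Forward: epicatechin gives the 8-bromo C4-ether electrophile and the tetrabenzyl nucleophile, then the 8-bromo dimer, aldehyde, chalcone, epoxy ketone and epoxy alcohol. The aryne annulation then closes ring C while introducing ring A, and hydrogenolysis ends the route.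
- Stereochemistry: C2/C3 of the two lower units come from (−)-epicatechin, and the lower C4 from anti attack on the flavan-4-yl cation. Upper C3/C4 come from the poly-L-leucine epoxidation, upper C2 from the CBS reduction, and upper C4 is inverted in the ring closure.
- Enabling feature: upper ring A is a 1,3,5-trioxygenated benzene carrying O1 and C4 on the adjacent carbons C8a and C4a, i.e. a 3,5-dialkoxybenzyne. Its C5 oxygen directs the oxygen nucleophile to C8a and the carbanion to C4a, and C4 is benzylic to the trioxygenated ring A of the middle unit, which activates it for endo attack.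

Key step: step 12

Assumptions: (−)-epicatechin, 1-[4-(benzyloxy)phenyl]ethan-1-one and 3,5-bis(benzyloxy)phenol are bought; poly-L-leucine is taken to give the (2R,3S)-epoxy ketone as with simple chalcones (poly-D-leucine would be used if the bulky aryl group reversed the sense).

**Step 1**
Reactants: 1 (−)-epicatechin
Product: 2 5,7,3',4'-tetra-O-benzyl-(−)-epicatechin
Conditions: BnBr, K2CO3, DMF, 0 °C to rt, argon
Reagents that add atoms: benzyl bromide, BrCc1ccccc1
Why: Williamson etherification in which K2CO3 deprotonates only the four phenols, so the secondary 3-OH stays free and the C2/C3 stereocentres are untouched under these mild, oxygen-free conditions.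

**Step 2**
Reactants: 2 5,7,3',4'-tetra-O-benzyl-(−)-epicatechin
Product: 3 8-bromo-5,7,3',4'-tetra-O-benzyl-(−)-epicatechin
Conditions: NBS, CH2Cl2, −40 °C to rt
Reagents that add atoms: N-bromosuccinimide, O=C1CCC(=O)N1Br
Why: Electrophilic aromatic bromination of the phloroglucinol-type ring A, which in 5,7-di-O-benzyl flavans occurs at C8 in preference to C6; the bromine later blocks self-coupling and is the handle for C8 metalation.

**Step 3**
Reactants: 3 8-bromo-5,7,3',4'-tetra-O-benzyl-(−)-epicatechin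
Product: 4 8-bromo-4β-(2-ethoxyethoxy)-5,7,3',4'-tetra-O-benzyl-epicatechin (2,3-cis-3,4-trans)
Conditions: DDQ, 2-ethoxyethanol, CH2Cl2, rt
Reagents that add atoms: 2-ethoxyethanol, CCOCCO
Why: Oxidative benzylic C–H etherification: DDQ abstracts hydride to give the ring-A-stabilised flavan-4-yl cation, which the alcohol captures anti to the 3-hydroxyl to give the 4β ether (this centre is ionised again in step 4, so its configuration is not critical).

**Step 4**
Reactants: 4 8-bromo-4β-(2-ethoxyethoxy)-5,7,3',4'-tetra-O-benzyl-epicatechin; 2 5,7,3',4'-tetra-O-benzyl-(−)-epicatechin (excess)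
Product: 5 8-bromo-5,7,3',4'-tetra-O-benzyl-epicatechin-(4β→8)-5,7,3',4'-tetra-O-benzyl-epicatechin (both 3-OH free)
Conditions: TMSOTf (cat.), CH2Cl2, −78 °C
Reagents that add atoms: none
Why: Lewis-acid-promoted Friedel–Crafts coupling of the flavan-4-yl cation; the 8-bromo group stops the electrophile from self-condensing, excess 2 reacts at its more nucleophilic C8, and attack anti to the C3 oxygen of the 2,3-cis cation sets the new C4 centre as 4β (3,4-trans).

**Step 5**
Reactants: 5 8-bromo-octa-O-benzyl dimer diol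
Product: 6 8-bromo-3,5,7,3',4'-penta-O-benzyl-epicatechin-(4β→8)-3,5,7,3',4'-penta-O-benzyl-epicatechin
Conditions: NaH, BnBr, n-Bu4NI (cat.), DMF, 0 °C to rt
Reagents that add atoms: benzyl bromide, BrCc1ccccc1
Why: Williamson etherification of the two secondary alkoxides, needed so that no free hydroxyl later quenches the aryllithium or competes with the carbinol oxygen for the aryne.

**Step 6**
Reactants: 6 8-bromo-deca-O-benzyl dimer
Product: 8 deca-O-benzyl-procyanidin B2 8-carbaldehyde (formyl on C8 of the upper unit), via aryllithium 7 (not isolated)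
Conditions: n-BuLi, THF, −78 °C; DMF, −78 to 0 °C; H2O
Reagents that add atoms: N,N-dimethylformamide, CN(C)C=O
Why: Bromine–lithium exchange at the aryl bromide flanked by two oxygens followed by formylation of the aryllithium with DMF (Bouveault-type aldehyde synthesis); benzyl ethers and stereocentres are inert at −78 °C.

**Step 7**
Reactants: 8 deca-O-benzyl-procyanidin B2 8-carbaldehyde; 9 1-[4-(benzyloxy)phenyl]ethan-1-one
Product: 10 (E)-1-[4-(benzyloxy)phenyl]-3-(deca-O-benzyl-procyanidin B2-8-yl)prop-2-en-1-one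
Conditions: KOH, EtOH/THF, rt
Reagents that add atoms: none
Why: Claisen–Schmidt (crossed aldol) condensation of a non-enolisable aldehyde with the methyl ketone enolate; E1cB dehydration gives the conjugated (E)-enone as the thermodynamic isomer.

**Step 8**
Reactants: 10 (E)-chalcone
Product: 11 (2R,3S)-1-[4-(benzyloxy)phenyl]-2,3-epoxy-3-(deca-O-benzyl-procyanidin B2-8-yl)propan-1-one (trans-epoxide)
Conditions: poly-L-leucine, urea–H2O2, DBU, THF, rt
Reagents that add atoms: urea–hydrogen peroxide, NC(N)=O.OO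
Why: Juliá–Colonna epoxidation, a peptide-catalysed Weitz–Scheffer reaction in which hydroperoxide adds to the β-carbon and the enolate closes the trans-epoxide; the helical poly-L-leucine selects the enone face and so sets (2R,3S), the future C3 and C4 of the upper unit, independently of the remote stereocentres.

**Step 9**
Reactants: 11 (2R,3S)-epoxy ketone
Product: 12 (1R,2S,3S)-1-[4-(benzyloxy)phenyl]-2,3-epoxy-3-(deca-O-benzyl-procyanidin B2-8-yl)propan-1-ol (threo, trans-epoxide)
Conditions: (R)-2-methyl-CBS-oxazaborolidine, catecholborane, toluene/CH2Cl2, −78 °C; MeOH, then pH 7 buffer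
Reagents that add atoms: none
Why: Corey–Bakshi–Shibata reduction; the ketone binds the oxazaborolidine boron anti to the aryl (large) group and receives hydride on one face, so the (R)-catalyst should give the (1R)-carbinol, i.e. the threo epoxy alcohol, against the erythro preference of simple hydrides, while the mild borane at low temperature spares the epoxide.

**Step 10**
Reactants: 13 3,5-bis(benzyloxy)phenol
Product: 14 2-bromo-3,5-bis(benzyloxy)phenol
Conditions: NBS, i-Pr2NH (cat.), CH2Cl2, −78 to 0 °C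
Reagents that add atoms: N-bromosuccinimide, O=C1CCC(=O)N1Br
Why: Amine-mediated ortho-selective electrophilic bromination of a phenol (N-bromoamine delivered by hydrogen bonding to the hydroxyl), which should place bromine at C2 between OH and OBn and not at the more hindered C4 between the two benzyloxy groups.

**Step 11**
Reactants: 14 2-bromo-3,5-bis(benzyloxy)phenol
Product: 17 3,5-bis(benzyloxy)-2-(trimethylsilyl)phenyl trifluoromethanesulfonate, via silyl ether 15 (not isolated), via lithium phenoxide 16 (not isolated)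
Conditions: HMDS, THF, 65 °C, then evaporation; n-BuLi, THF, −78 °C; Tf2O, −78 °C
Reagents that add atoms: hexamethyldisilazane, C[Si](C)(C)N[Si](C)(C)C; trifluoromethanesulfonic anhydride, O=S(=O)(OS(=O)(=O)C(F)(F)F)C(F)(F)F
Why: Standard route to ortho-silylaryl triflates: O-silylation, bromine–lithium exchange, anionic 1,3 O-to-C silyl migration (retro-Brook rearrangement) and triflation of the resulting phenoxide.

**Step 12**
Reactants: 12 (1R,2S,3S)-epoxy alcohol; 17 3,5-bis(benzyloxy)-2-(trimethylsilyl)phenyl trifluoromethanesulfonate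
Product: 21 5,7,4'-tri-O-benzyl-epiafzelechin-(4β→8)-3,5,7,3',4'-penta-O-benzyl-epicatechin-(4β→8)-3,5,7,3',4'-penta-O-benzyl-epicatechin (upper 3-OH free), via potassium alkoxide 18 (not isolated), via aryne 19 (not isolated), via aryl anion 20 (not isolated)
Conditions: KH, 18-crown-6, THF, 0 °C; then KF, 17 (slow addition, slight excess), 0 °C to rt; H2O
Reagents that add atoms: none
Why: Proposed new method: Fluoride removes the trimethylsilyl group of 17 and triflate leaves to give aryne 19; alkoxide 18 adds through oxygen to the aryne carbon remote from the flanking benzyloxy group (the future C8a), so the carbanion of 20 sits ortho to that benzyloxy group (the future C4a), and this aryl anion opens the epoxide at C4 with inversion. The closest known reaction types are aryne annulations in which an oxygen nucleophile adds and the aryl anion is caught by a tethered ester, ketone or Michael acceptor (xanthone and xanthene syntheses), the insertion of arynes into the C–O bond of epoxides, and Parham-type cyclisations of aryl metals onto epoxides. Ring C of the upper unit is closed in the 6-endo-tet mode at the epoxide, the competing 5-exo attack at C3 leading to a 2,3-dihydrobenzofuran. C2 and C3 keep the configurations set in steps 9 and 8 because none of their bonds is broken and the epoxide oxygen becomes the 3-hydroxyl, while C4 is set as 4β (3,4-trans) by backside displacement at the (S)-configured epoxide carbon; if the opening has ion-pair character the same isomer is expected, since the C4 aryl group then takes the pseudoaxial position away from the 5-benzyloxy group. The step needs regioselective O-addition to the unsymmetrical aryne (secured by inductive polarisation of the triple bond by the adjacent benzyloxy group), endo over exo epoxide opening (secured by C4 being benzylic to the 2,4,6-trioxygenated ring A of the middle unit while C3 is flanked by two substituted carbons), and reaction of 18 in preference to the hindered axial C3 alkoxide of the product (secured by slow addition of only a slight excess of 17). The absence of any proton source (preformed alkoxide, aprotic solvent) should let the aryl anion cyclise before it is quenched.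

**Step 13**
Reactants: 21 trideca-O-benzyl trimer
Product: 22 epiafzelechin-(4β→8)-epicatechin-(4β→8)-epicatechin (CNP0158921.2)
Conditions: H2 (1 atm), Pd(OH)2/C, THF/MeOH/H2O, rt
Reagents that add atoms: none
Why: Hydrogenolysis of the thirteen benzyl ethers over Pd(OH)2 on carbon; the flavan C2–O1 bonds and the interflavan bonds normally survive these conditions in procyanidin deprotections, and no stereocentre is affected.

**Compound list**

1 | (−)-epicatechin, (2R,3R) | c1c(O)cc(O)c2c1O[C@H](c1ccc(O)c(O)c1)[C@H](O)C2 | starting material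

2 | 5,7,3',4'-tetra-O-benzyl-(−)-epicatechin | c1c(OCc3ccccc3)cc(OCc3ccccc3)c2c1O[C@H](c1ccc(OCc3ccccc3)c(OCc3ccccc3)c1)[C@H](O)C2 | intermediate

3 | 8-bromo-5,7,3',4'-tetra-O-benzyl-(−)-epicatechin | Brc1c(OCc3ccccc3)cc(OCc3ccccc3)c2c1O[C@H](c1ccc(OCc3ccccc3)c(OCc3ccccc3)c1)[C@H](O)C2 | intermediate

4 | 8-bromo-4β-(2-ethoxyethoxy)-5,7,3',4'-tetra-O-benzyl-epicatechin (2,3-cis-3,4-trans) | Brc1c(OCc3ccccc3)cc(OCc3ccccc3)c2c1O[C@H](c1ccc(OCc3ccccc3)c(OCc3ccccc3)c1)[C@H](O)[C@H]2OCCOCC | intermediate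

5 | 8-bromo-5,7,3',4'-tetra-O-benzyl-epicatechin-(4β→8)-5,7,3',4'-tetra-O-benzyl-epicatechin | Brc1c(OCc3ccccc3)cc(OCc3ccccc3)c2c1O[C@H](c1ccc(OCc3ccccc3)c(OCc3ccccc3)c1)[C@H](O)[C@H]2c1c(OCc3ccccc3)cc(OCc3ccccc3)c2c1O[C@H](c1ccc(OCc3ccccc3)c(OCc3ccccc3)c1)[C@H](O)C2 | intermediate

6 | 8-bromo-3,5,7,3',4'-penta-O-benzyl-epicatechin-(4β→8)-3,5,7,3',4'-penta-O-benzyl-epicatechin | Brc1c(OCc3ccccc3)cc(OCc3ccccc3)c2c1O[C@H](c1ccc(OCc3ccccc3)c(OCc3ccccc3)c1)[C@H](OCc3ccccc3)[C@H]2c1c(OCc3ccccc3)cc(OCc3ccccc3)c2c1O[C@H](c1ccc(OCc3ccccc3)c(OCc3ccccc3)c1)[C@H](OCc3ccccc3)C2 | intermediate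

7 | 8-lithio-deca-O-benzyl-procyanidin B2 (aryllithium at C8 of the upper unit) | [Li]c1c(OCc3ccccc3)cc(OCc3ccccc3)c2c1O[C@H](c1ccc(OCc3ccccc3)c(OCc3ccccc3)c1)[C@H](OCc3ccccc3)[C@H]2c1c(OCc3ccccc3)cc(OCc3ccccc3)c2c1O[C@H](c1ccc(OCc3ccccc3)c(OCc3ccccc3)c1)[C@H](OCc3ccccc3)C2 | intermediate

8 | deca-O-benzyl-procyanidin B2 8-carbaldehyde | O=Cc1c(OCc3ccccc3)cc(OCc3ccccc3)c2c1O[C@H](c1ccc(OCc3ccccc3)c(OCc3ccccc3)c1)[C@H](OCc3ccccc3)[C@H]2c1c(OCc3ccccc3)cc(OCc3ccccc3)c2c1O[C@H](c1ccc(OCc3ccccc3)c(OCc3ccccc3)c1)[C@H](OCc3ccccc3)C2 | intermediate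

9 | 1-[4-(benzyloxy)phenyl]ethan-1-one | CC(=O)c1ccc(OCc2ccccc2)cc1 | starting material

10 | (E)-1-[4-(benzyloxy)phenyl]-3-(deca-O-benzyl-procyanidin B2-8-yl)prop-2-en-1-one | c1ccccc1COc1ccc(cc1)C(=O)/C=C/c1c(OCc3ccccc3)cc(OCc3ccccc3)c2c1O[C@H](c1ccc(OCc3ccccc3)c(OCc3ccccc3)c1)[C@H](OCc3ccccc3)[C@H]2c1c(OCc3ccccc3)cc(OCc3ccccc3)c2c1O[C@H](c1ccc(OCc3ccccc3)c(OCc3ccccc3)c1)[C@H](OCc3ccccc3)C2 | intermediate

11 | (2R,3S)-1-[4-(benzyloxy)phenyl]-2,3-epoxy-3-(deca-O-benzyl-procyanidin B2-8-yl)propan-1-one | c1ccccc1COc1ccc(cc1)C(=O)[C@@H]1O[C@H]1c1c(OCc3ccccc3)cc(OCc3ccccc3)c2c1O[C@H](c1ccc(OCc3ccccc3)c(OCc3ccccc3)c1)[C@H](OCc3ccccc3)[C@H]2c1c(OCc3ccccc3)cc(OCc3ccccc3)c2c1O[C@H](c1ccc(OCc3ccccc3)c(OCc3ccccc3)c1)[C@H](OCc3ccccc3)C2 | intermediate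

12 | (1R,2S,3S)-1-[4-(benzyloxy)phenyl]-2,3-epoxy-3-(deca-O-benzyl-procyanidin B2-8-yl)propan-1-ol | c1ccccc1COc1ccc(cc1)[C@@H](O)[C@@H]1O[C@H]1c1c(OCc3ccccc3)cc(OCc3ccccc3)c2c1O[C@H](c1ccc(OCc3ccccc3)c(OCc3ccccc3)c1)[C@H](OCc3ccccc3)[C@H]2c1c(OCc3ccccc3)cc(OCc3ccccc3)c2c1O[C@H](c1ccc(OCc3ccccc3)c(OCc3ccccc3)c1)[C@H](OCc3ccccc3)C2 | intermediate

13 | 3,5-bis(benzyloxy)phenol | Oc1cc(OCc2ccccc2)cc(OCc2ccccc2)c1 | starting material

14 | 2-bromo-3,5-bis(benzyloxy)phenol | Oc1cc(OCc2ccccc2)cc(OCc2ccccc2)c1Br | intermediate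

15 | [2-bromo-3,5-bis(benzyloxy)phenoxy]trimethylsilane | C[Si](C)(C)Oc1cc(OCc2ccccc2)cc(OCc2ccccc2)c1Br | intermediate

16 | lithium 3,5-bis(benzyloxy)-2-(trimethylsilyl)phenoxide | [Li+].[O-]c1cc(OCc2ccccc2)cc(OCc2ccccc2)c1[Si](C)(C)C | intermediate

17 | 3,5-bis(benzyloxy)-2-(trimethylsilyl)phenyl trifluoromethanesulfonate | C[Si](C)(C)c1c(OS(=O)(=O)C(F)(F)F)cc(OCc2ccccc2)cc1OCc1ccccc1 | intermediate

18 | potassium alkoxide of 12 | [K+].c1ccccc1COc1ccc(cc1)[C@@H]([O-])[C@@H]1O[C@H]1c1c(OCc3ccccc3)cc(OCc3ccccc3)c2c1O[C@H](c1ccc(OCc3ccccc3)c(OCc3ccccc3)c1)[C@H](OCc3ccccc3)[C@H]2c1c(OCc3ccccc3)cc(OCc3ccccc3)c2c1O[C@H](c1ccc(OCc3ccccc3)c(OCc3ccccc3)c1)[C@H](OCc3ccccc3)C2 | intermediate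

19 | 3,5-bis(benzyloxy)benzyne | C1#CC(OCc2ccccc2)=CC(OCc2ccccc2)=C1 | intermediate

20 | aryl potassium species: O-[3,5-bis(benzyloxy)-2-potassiophenyl] ether of 12 | c1ccccc1COc1ccc(cc1)[C@@H](Oc1cc(OCc3ccccc3)cc(OCc3ccccc3)c1[K])[C@@H]1O[C@H]1c1c(OCc3ccccc3)cc(OCc3ccccc3)c2c1O[C@H](c1ccc(OCc3ccccc3)c(OCc3ccccc3)c1)[C@H](OCc3ccccc3)[C@H]2c1c(OCc3ccccc3)cc(OCc3ccccc3)c2c1O[C@H](c1ccc(OCc3ccccc3)c(OCc3ccccc3)c1)[C@H](OCc3ccccc3)C2 | intermediate

21 | 5,7,4'-tri-O-benzyl-epiafzelechin-(4β→8)-3,5,7,3',4'-penta-O-benzyl-epicatechin-(4β→8)-3,5,7,3',4'-penta-O-benzyl-epicatechin | c1ccccc1COc1ccc([C@H]2Oc3cc(OCc5ccccc5)cc(OCc5ccccc5)c3[C@H](c3c(OCc5ccccc5)cc(OCc5ccccc5)c4c3O[C@H](c3ccc(OCc5ccccc5)c(OCc5ccccc5)c3)[C@H](OCc5ccccc5)[C@H]4c3c(OCc5ccccc5)cc(OCc5ccccc5)c4c3O[C@H](c3ccc(OCc5ccccc5)c(OCc5ccccc5)c3)[C@H](OCc5ccccc5)C4)[C@H]2O)cc1 | intermediate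

22 | epiafzelechin-(4β→8)-epicatechin-(4β→8)-epicatechin; upper unit (2R,3R,4R), middle unit (2R,3R,4S), lower unit (2R,3R) | Oc1ccc([C@H]2Oc3cc(O)cc(O)c3[C@H](c3c(O)cc(O)c4c3O[C@H](c3ccc(O)c(O)c3)[C@H](O)[C@H]4c3c(O)cc(O)c4c3O[C@H](c3ccc(O)c(O)c3)[C@H](O)C4)[C@H]2O)cc1 | target

**Step count**
Total step count: 13. Longest linear sequence: 11 steps (steps 1–9, 12 and 13); steps 10 and 11 prepare the aryne precursor.

**Steps most likely to fail**

Step 12 (proposed new method). The aryl anion may be quenched by proton transfer, from the medium or from the benzylic C2–H, before it reaches the epoxide. It may also open the epoxide in the exo sense at C3. The alkoxide may migrate the epoxide in a Payne rearrangement before it meets the aryne, and the product alkoxide may be arylated by excess aryne. The fallback gives up the annulation and forms the upper interflavan bond by the classical cation coupling. It sets out from 6, which is debrominated (n-BuLi, THF, −78 °C, then H2O) to deca-O-benzyl-procyanidin B2 F1. Purchased (−)-epiafzelechin is benzylated (BnBr, K2CO3, DMF) to 5,7,4'-tri-O-benzyl-epiafzelechin F2 and oxidised (DDQ, 2-ethoxyethanol, CH2Cl2) to its 4β-(2-ethoxyethoxy) ether F3. Coupling of F3 with excess F1 (TMSOTf, CH2Cl2, −78 °C) should occur mainly at the upper-unit C8 of F1, anti to the C3 hydroxyl, and returns to the route at 21.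

Step 8. The enone carries an electron-rich, doubly ortho-substituted β-aryl group, so hydroperoxide addition may be slow, and the bulk of the dimer may erode facial control by the polypeptide. The fallback replaces nucleophilic epoxidation of the enone by electrophilic, reagent-controlled epoxidation of the electron-rich alkene. From 10, Luche reduction (NaBH4, CeCl3·7H2O, MeOH/THF, 0 °C) gives the allylic alcohol F4 as a mixture of carbinol epimers. Shi epoxidation with the enantiomer of the fructose-derived ketone (KHSO5, K2CO3, pH 10.5 buffer, MeCN/dimethoxymethane, 0 °C) should give the (2S,3S)-epoxy alcohols F5. Buffered Dess–Martin oxidation (NaHCO3, CH2Cl2) then returns to the route at 11.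

Step 9. Catalyst control may not override the intrinsic erythro preference of the epoxy ketone, giving poor diastereoselectivity, and the boron Lewis acid may open the electron-rich benzylic epoxide. The fallback accepts substrate control and corrects the carbinol afterwards. From 11, chelation-controlled reduction (Zn(BH4)2, Et2O, −20 °C) gives the erythro (1S,2S,3S)-epoxy alcohol F6. Mitsunobu inversion (4-nitrobenzoic acid, PPh3, DIAD, THF, 0 °C) gives the (1R)-4-nitrobenzoate F7, and methanolysis (K2CO3, MeOH) returns to the route at 12.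

**Further compounds**

F1 | step 12 | deca-O-benzyl-procyanidin B2 | c1c(OCc3ccccc3)cc(OCc3ccccc3)c2c1O[C@H](c1ccc(OCc3ccccc3)c(OCc3ccccc3)c1)[C@H](OCc3ccccc3)[C@H]2c1c(OCc3ccccc3)cc(OCc3ccccc3)c2c1O[C@H](c1ccc(OCc3ccccc3)c(OCc3ccccc3)c1)[C@H](OCc3ccccc3)C2

F2 | step 12 | 5,7,4'-tri-O-benzyl-(−)-epiafzelechin | c1c(OCc3ccccc3)cc(OCc3ccccc3)c2c1O[C@H](c1ccc(OCc3ccccc3)cc1)[C@H](O)C2

F3 | step 12 | 4β-(2-ethoxyethoxy)-5,7,4'-tri-O-benzyl-epiafzelechin | c1c(OCc3ccccc3)cc(OCc3ccccc3)c2c1O[C@H](c1ccc(OCc3ccccc3)cc1)[C@H](O)[C@H]2OCCOCC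

F4 | step 8 | (E)-1-[4-(benzyloxy)phenyl]-3-(deca-O-benzyl-procyanidin B2-8-yl)prop-2-en-1-ol (carbinol epimers) | c1ccccc1COc1ccc(cc1)C(O)/C=C/c1c(OCc3ccccc3)cc(OCc3ccccc3)c2c1O[C@H](c1ccc(OCc3ccccc3)c(OCc3ccccc3)c1)[C@H](OCc3ccccc3)[C@H]2c1c(OCc3ccccc3)cc(OCc3ccccc3)c2c1O[C@H](c1ccc(OCc3ccccc3)c(OCc3ccccc3)c1)[C@H](OCc3ccccc3)C2

F5 | step 8 | (2S,3S)-1-[4-(benzyloxy)phenyl]-2,3-epoxy-3-(deca-O-benzyl-procyanidin B2-8-yl)propan-1-ol (carbinol epimers) | c1ccccc1COc1ccc(cc1)C(O)[C@@H]1O[C@H]1c1c(OCc3ccccc3)cc(OCc3ccccc3)c2c1O[C@H](c1ccc(OCc3ccccc3)c(OCc3ccccc3)c1)[C@H](OCc3ccccc3)[C@H]2c1c(OCc3ccccc3)cc(OCc3ccccc3)c2c1O[C@H](c1ccc(OCc3ccccc3)c(OCc3ccccc3)c1)[C@H](OCc3ccccc3)C2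

F6 | step 9 | (1S,2S,3S)-1-[4-(benzyloxy)phenyl]-2,3-epoxy-3-(deca-O-benzyl-procyanidin B2-8-yl)propan-1-ol (erythro) | c1ccccc1COc1ccc(cc1)[C@H](O)[C@@H]1O[C@H]1c1c(OCc3ccccc3)cc(OCc3ccccc3)c2c1O[C@H](c1ccc(OCc3ccccc3)c(OCc3ccccc3)c1)[C@H](OCc3ccccc3)[C@H]2c1c(OCc3ccccc3)cc(OCc3ccccc3)c2c1O[C@H](c1ccc(OCc3ccccc3)c(OCc3ccccc3)c1)[C@H](OCc3ccccc3)C2

F7 | step 9 | 4-nitrobenzoate of 12, (1R,2R,3S) | c1ccccc1COc1ccc(cc1)[C@@H](OC(=O)c1ccc(cc1)[N+](=O)[O-])[C@@H]1O[C@H]1c1c(OCc3ccccc3)cc(OCc3ccccc3)c2c1O[C@H](c1ccc(OCc3ccccc3)c(OCc3ccccc3)c1)[C@H](OCc3ccccc3)[C@H]2c1c(OCc3ccccc3)cc(OCc3ccccc3)c2c1O[C@H](c1ccc(OCc3ccccc3)c(OCc3ccccc3)c1)[C@H](OCc3ccccc3)C2
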